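**Retrosynthetic overview**
1. Floranol 22 ⇐ cleavage of three MOM ethers from 21 ⇐ loss of an allyl carboxylate from C3 of crossed-benzoin product 18.
2. Key disconnection: the C4–C3 bond of ring C. The C4(=O)–C3(OH) α-ketol is a benzoin retron, with C4 from the ring A aldehyde (acyl anion through a carbene) and C3 from the ketone of an α-keto ester.
3. Enabling feature: in ring C the α-ketol C4(=O)–C3(OH) lies next to C2, whose hydrogen is benzylic to ring B, α to O1 and, in the precursor, α to the C3 keto ester. C2 therefore racemizes and is set by dynamic kinetic resolution during ring closure; the ester on C3 makes the acceptor a ketone and later leaves as CO2.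
4. The ring-closure precursor forms in the same flask by O1–C2 etherification of salicylaldehyde 9 (ring A) with racemic chloro keto ester 16 (ring B, C2, C3).
5. Ring order: rings A and B are bought as arenes (2-methoxyresorcinol, salicylaldehyde); ring C is the only ring formed (step 10). Aldehyde 9 comes from C–H borylation/oxidation, a reverse-prenyl Claisen rearrangement and ortho-formylation.

Key step: step 10

Assumption: the target is the (2R,3R)-trans isomer written in the SMILES; the sense of induction of the triazolium carbene in step 10 cannot be fixed in advance, so the (5aR,10bS) catalyst is written and its commercially available antipode is used should C2 form with the opposite configuration.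

**Route**

Step 1
Reactants: 1 2-methoxyresorcinol (2-methoxybenzene-1,3-diol)
Product: 2 2-methoxy-1,3-bis(methoxymethoxy)benzene
Conditions: MOMCl (2.5 equiv), iPr2NEt, CH2Cl2, 0 → 23 °C
Reagents that add atoms: chloromethyl methyl ether (MOMCl), COCCl
Why: Double O-alkylation of the two phenols (Williamson-type acetal formation) should protect both oxygens as base-stable MOM ethers; no stereocenter is involved.

Step 2
Reactants: 2 2-methoxy-1,3-bis(methoxymethoxy)benzene
Product: 4 4-methoxy-3,5-bis(methoxymethoxy)phenol, via aryl pinacol boronate 3 (not isolated)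
Conditions: [Ir(OMe)(cod)]2 (1.5 mol %), 4,4′-di-tert-butyl-2,2′-bipyridine (3 mol %), B2pin2, THF, 80 °C; then 30% H2O2, aq. NaOH, 0 °C
Reagents that add atoms: bis(pinacolato)diboron, CC1(C)OB(OC1(C)C)B1OC(C)(C)C(C)(C)O1 (boron of 3 only); hydrogen peroxide, OO (oxygen of 4)
Why: Sterically governed iridium-catalysed C–H borylation should take the only C–H without an ortho substituent (C5 of the 1,2,3-trisubstituted ring), and boronate oxidation then gives the phenol (C–H borylation/oxidation).

Step 3
Reactants: 4 4-methoxy-3,5-bis(methoxymethoxy)phenol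
Product: 5 2-methoxy-1,3-bis(methoxymethoxy)-5-[(2-methylbut-3-yn-2-yl)oxy]benzene
Conditions: 3-chloro-3-methylbut-1-yne, DBU, CuCl2 (1 mol %), MeCN, 0 °C
Reagents that add atoms: 3-chloro-3-methylbut-1-yne, CC(C)(Cl)C#C
Why: Copper-catalysed propargylic etherification of a phenol with the tertiary propargylic chloride is the standard entry to 1,1-dimethylpropargyl aryl ethers.

Step 4
Reactants: 5 2-methoxy-1,3-bis(methoxymethoxy)-5-[(2-methylbut-3-yn-2-yl)oxy]benzene
Product: 6 2-methoxy-1,3-bis(methoxymethoxy)-5-[(2-methylbut-3-en-2-yl)oxy]benzene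
Conditions: H2 (1 atm), Pd/CaCO3 poisoned with Pb(OAc)2 (Lindlar catalyst), quinoline, EtOAc, 23 °C
Reagents that add atoms: none
Why: Lindlar semi-hydrogenation should stop at the terminal alkene and leave the acetals untouched.

Step 5
Reactants: 6 2-methoxy-1,3-bis(methoxymethoxy)-5-[(2-methylbut-3-en-2-yl)oxy]benzene
Product: 7 4-methoxy-3,5-bis(methoxymethoxy)-2-(3-methylbut-2-en-1-yl)phenol
Conditions: PhNEt2, 120 °C
Reagents that add atoms: none
Why: Aromatic Claisen rearrangement ([3,3]) of the 1,1-dimethylallyl aryl ether moves the allyl unit with allylic inversion to one of the two equivalent ortho positions, giving the linear prenyl group beside the regenerated phenol.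

Step 6
Reactants: 7 4-methoxy-3,5-bis(methoxymethoxy)-2-(3-methylbut-2-en-1-yl)phenol
Product: 9 2-hydroxy-5-methoxy-4,6-bis(methoxymethoxy)-3-(3-methylbut-2-en-1-yl)benzaldehyde, via salicyl alcohol 8 (not isolated)
Conditions: MgCl2, Et3N, (CH2O)n, MeCN, 80 °C
Reagents that add atoms: paraformaldehyde (formaldehyde), C=O
Why: Magnesium-mediated ortho-formylation of phenols (Casnati–Skattebøl) should hydroxymethylate the only free ortho position through the magnesium phenoxide, and a second formaldehyde oxidizes the benzylic alkoxide by hydride transfer.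

Step 7
Reactants: 10 salicylaldehyde
Product: 11 2-(methoxymethoxy)benzaldehyde
Conditions: MOMCl, iPr2NEt, CH2Cl2, 0 → 23 °C
Reagents that add atoms: chloromethyl methyl ether (MOMCl), COCCl
Why: O-alkylation of the phenol (Williamson-type) masks the future 2′-hydroxyl of ring B as a MOM ether.

Step 8
Reactants: 12 dichloroacetyl chloride; 13 allyl alcohol
Product: 14 allyl dichloroacetate
Conditions: pyridine, CH2Cl2, 0 °C
Reagents that add atoms: none
Why: Acylation of the alcohol by the acid chloride gives the allyl ester needed for a later non-hydrolytic removal of the carboxyl group.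

Step 9
Reactants: 11 2-(methoxymethoxy)benzaldehyde; 14 allyl dichloroacetate
Product: 16 allyl 3-chloro-3-[2-(methoxymethoxy)phenyl]-2-oxopropanoate (racemic), via chloro glycidic ester 15 (not isolated)
Conditions: KN(SiMe3)2, THF, −78 → 0 °C; then PhMe, 60 °C
Reagents that add atoms: none
Why: Darzens condensation of the dichloroacetate enolate with the aldehyde gives the α-chloro glycidic ester, which opens at the benzylic carbon with 1,2-chloride shift to the β-chloro α-keto ester (the known Darzens/rearrangement route to 3-chloro-2-oxo esters); the new center is racemic, which is what step 10 needs.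

Step 10
Reactants: 9 2-hydroxy-5-methoxy-4,6-bis(methoxymethoxy)-3-(3-methylbut-2-en-1-yl)benzaldehyde; 16 allyl 3-chloro-3-[2-(methoxymethoxy)phenyl]-2-oxopropanoate (racemic)
Product: 18 allyl (2R,3R)-3-hydroxy-6-methoxy-5,7-bis(methoxymethoxy)-2-[2-(methoxymethoxy)phenyl]-8-(3-methylbut-2-en-1-yl)-4-oxochromane-3-carboxylate, via keto aldehyde 17 (not isolated)
Conditions: Cs2CO3 (1.1 equiv), THF, 0 → 23 °C; then (5aR,10bS)-2-(pentafluorophenyl)-5a,10b-dihydro-4H,6H-indeno[2,1-b][1,2,4]triazolo[4,3-d][1,4]oxazin-2-ium tetrafluoroborate (15 mol %), 23 °C, Ar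
Reagents that add atoms: none
Why: Proposed new method: the cesium phenoxide of 9 displaces the doubly activated benzylic chloride of 16 (the Williamson stage of a Rap–Stoermer reaction) to give keto aldehyde 17, whose C2–H (benzylic, α to O1 and α to the keto ester) exchanges through the enol so that the enantiomers of 17 interconvert; the triazolylidene then adds to the only aldehyde (future C4), the Breslow intermediate attacks the C3 ketone to form C3–C4, and proton transfer with loss of the carbene leaves the C4 ketone. The closest known reactions are the enantioselective intramolecular aldehyde–ketone crossed benzoin that gives 3-hydroxychroman-4-ones and the dynamic kinetic crossed benzoin of racemic β-halo α-keto esters with aldehydes under chiral triazolium carbene catalysis; their union on a β-aryloxy β-aryl α-keto ester is what is new. Ring C closes in the 6-exo-trig mode, the attacked C3=O being exocyclic to the forming pyranone. The catalyst fixes the attacked face of the ketone (C3), and C2 is set by dynamic kinetic resolution, because only the epimer that keeps the C2 aryl group pseudo-equatorial and the C3 ester anti to the azolium in the chair-like transition state should cyclize quickly while the other returns to the enol; once ring C is closed C3 is quaternary, so C2 can no longer epimerize by enolization or by opening of ring C. The step needs donor/acceptor regioselectivity, secured because the acceptor is a ketone (there is no second aldehyde, hence no Breslow intermediate that could expel the aryloxide), and it needs the benzoin closure to outrun the 5-exo aldol of the C2 enolate onto the aldehyde, which the mild carbonate base and the reversibility of that congested aldol should secure.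

Step 11
Reactants: 18 allyl (2R,3R)-3-hydroxy-6-methoxy-5,7-bis(methoxymethoxy)-2-[2-(methoxymethoxy)phenyl]-8-(3-methylbut-2-en-1-yl)-4-oxochromane-3-carboxylate
Product: 21 (2R,3R)-3-hydroxy-6-methoxy-5,7-bis(methoxymethoxy)-2-[2-(methoxymethoxy)phenyl]-8-(3-methylbut-2-en-1-yl)chroman-4-one, via keto acid 19 (not isolated), via enediol 20 (not isolated)
Conditions: Pd(OAc)2 (5 mol %), PPh3 (20 mol %), HCO2H (3 equiv), Et3N (3.6 equiv), THF, 23 → 40 °C
Reagents that add atoms: none
Why: Tsuji–Trost deallylation with decarboxylation: zerovalent palladium ionizes the allyl ester, formate reduces the allyl fragment to propene, the α-hydroxy β-keto acid 19 loses CO2 to enediol 20, and 20 ketonizes to the conjugated C4 ketone; C3 is set under thermodynamic control (buffered enolization through 20 should place the hydroxyl and the aryl group trans-diequatorial, so either C3 epimer of 18 converges), while C2 from step 10 is not touched.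

Step 12
Reactants: 21 (2R,3R)-3-hydroxy-6-methoxy-5,7-bis(methoxymethoxy)-2-[2-(methoxymethoxy)phenyl]-8-(3-methylbut-2-en-1-yl)chroman-4-one
Product: 22 floranol, (2R,3R)-3,5,7-trihydroxy-2-(2-hydroxyphenyl)-6-methoxy-8-(3-methylbut-2-en-1-yl)chroman-4-one
Conditions: 3 M HCl, MeOH, 40 °C
Reagents that add atoms: none
Why: Acid-catalysed acetal methanolysis should remove the three MOM ethers without forming or breaking a stereocenter (C2 is not acidic, C3 stays in its preferred trans arrangement), and the mild conditions should keep the prenyl group from cyclizing onto the 7-hydroxyl.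

**Compound list**
1 | 2-methoxyresorcinol (2-methoxybenzene-1,3-diol) | COc1c(O)cccc1O | starting material
2 | 2-methoxy-1,3-bis(methoxymethoxy)benzene | COCOc1cccc(OCOC)c1OC | intermediate
3 | 2-[4-methoxy-3,5-bis(methoxymethoxy)phenyl]-4,4,5,5-tetramethyl-1,3,2-dioxaborolane | COCOc1cc(B2OC(C)(C)C(C)(C)O2)cc(OCOC)c1OC | intermediate (not isolated)
4 | 4-methoxy-3,5-bis(methoxymethoxy)phenol | COCOc1cc(O)cc(OCOC)c1OC | intermediate
5 | 2-methoxy-1,3-bis(methoxymethoxy)-5-[(2-methylbut-3-yn-2-yl)oxy]benzene | COCOc1cc(OC(C)(C)C#C)cc(OCOC)c1OC | intermediate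
6 | 2-methoxy-1,3-bis(methoxymethoxy)-5-[(2-methylbut-3-en-2-yl)oxy]benzene | COCOc1cc(OC(C)(C)C=C)cc(OCOC)c1OC | intermediate
7 | 4-methoxy-3,5-bis(methoxymethoxy)-2-(3-methylbut-2-en-1-yl)phenol | COCOc1cc(O)c(CC=C(C)C)c(OCOC)c1OC | intermediate
8 | 2-(hydroxymethyl)-4-methoxy-3,5-bis(methoxymethoxy)-6-(3-methylbut-2-en-1-yl)phenol | COCOc1c(CO)c(O)c(CC=C(C)C)c(OCOC)c1OC | intermediate (not isolated)
9 | 2-hydroxy-5-methoxy-4,6-bis(methoxymethoxy)-3-(3-methylbut-2-en-1-yl)benzaldehyde | COCOc1c(C=O)c(O)c(CC=C(C)C)c(OCOC)c1OC | intermediate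
10 | salicylaldehyde | O=Cc1ccccc1O | starting material
11 | 2-(methoxymethoxy)benzaldehyde | COCOc1ccccc1C=O | intermediate
12 | dichloroacetyl chloride | O=C(Cl)C(Cl)Cl | starting material
13 | allyl alcohol | C=CCO | starting material
14 | allyl dichloroacetate | C=CCOC(=O)C(Cl)Cl | intermediate
15 | allyl 2-chloro-3-[2-(methoxymethoxy)phenyl]oxirane-2-carboxylate (racemic) | C=CCOC(=O)C1(Cl)OC1c1ccccc1OCOC | intermediate (not isolated)
16 | allyl 3-chloro-3-[2-(methoxymethoxy)phenyl]-2-oxopropanoate (racemic) | C=CCOC(=O)C(=O)C(Cl)c1ccccc1OCOC | intermediate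
17 | allyl 3-[2-formyl-4-methoxy-3,5-bis(methoxymethoxy)-6-(3-methylbut-2-en-1-yl)phenoxy]-3-[2-(methoxymethoxy)phenyl]-2-oxopropanoate (racemic, enolizing) | C=CCOC(=O)C(=O)C(Oc1c(C=O)c(OCOC)c(OC)c(OCOC)c1CC=C(C)C)c1ccccc1OCOC | intermediate (not isolated)
18 | allyl (2R,3R)-3-hydroxy-6-methoxy-5,7-bis(methoxymethoxy)-2-[2-(methoxymethoxy)phenyl]-8-(3-methylbut-2-en-1-yl)-4-oxochromane-3-carboxylate (hydroxyl trans to the C2 aryl group) | COc1c(OCOC)c(CC=C(C)C)c2c(c1OCOC)C(=O)[C@](C(=O)OCC=C)(O)[C@@H](c1ccccc1OCOC)O2 | intermediate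
19 | (2R,3R)-3-hydroxy-6-methoxy-5,7-bis(methoxymethoxy)-2-[2-(methoxymethoxy)phenyl]-8-(3-methylbut-2-en-1-yl)-4-oxochromane-3-carboxylic acid | COc1c(OCOC)c(CC=C(C)C)c2c(c1OCOC)C(=O)[C@](C(=O)O)(O)[C@@H](c1ccccc1OCOC)O2 | intermediate (not isolated)
20 | (2R)-6-methoxy-5,7-bis(methoxymethoxy)-2-[2-(methoxymethoxy)phenyl]-8-(3-methylbut-2-en-1-yl)-2H-chromene-3,4-diol | COc1c(OCOC)c(CC=C(C)C)c2c(c1OCOC)C(O)=C(O)[C@@H](c1ccccc1OCOC)O2 | intermediate (not isolated)
21 | (2R,3R)-3-hydroxy-6-methoxy-5,7-bis(methoxymethoxy)-2-[2-(methoxymethoxy)phenyl]-8-(3-methylbut-2-en-1-yl)chroman-4-one | COc1c(OCOC)c(CC=C(C)C)c2c(c1OCOC)C(=O)[C@H](O)[C@@H](c1ccccc1OCOC)O2 | intermediate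
22 | floranol, (2R,3R)-3,5,7-trihydroxy-2-(2-hydroxyphenyl)-6-methoxy-8-(3-methylbut-2-en-1-yl)chroman-4-one | COc1c(O)c(CC=C(C)C)c2c(c1O)C(=O)[C@H](O)[C@@H](c1ccccc1O)O2 | target

**Step count**
Total steps: 12. Longest linear sequence: 9 (steps 1–6, 10, 11, 12).

**Steps most likely to fail**

Step 10 (bears the label). Two things may go wrong.
- Carbene addition to the di-ortho-oxygenated, electron-rich aldehyde may be slow. The reversible 5-exo aldol of the C2 enolate onto the aldehyde (benzofuranol formation), or alkylation of the carbene by residual chloride, could then take over.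
- The coupling between the catalyst-controlled ketone face and the C2 epimer may be weak. Once C3 is erased in step 11 this would show as low enantiomeric purity at C2.

The fallback uses known chemistry and closes ring C through O1–C2 instead; it sets out from 9 (with 11) and comes back to the route at 21. O-Allylation of 9 (allyl bromide, K2CO3, DMF) should give 2-(allyloxy)-5-methoxy-4,6-bis(methoxymethoxy)-3-(3-methylbut-2-en-1-yl)benzaldehyde F1. Addition of MeMgBr gives the carbinol 1-[2-(allyloxy)-5-methoxy-4,6-bis(methoxymethoxy)-3-(3-methylbut-2-en-1-yl)phenyl]ethan-1-ol F2, and Dess–Martin oxidation gives the corresponding ethan-1-one F3. Claisen–Schmidt condensation of F3 with 11 (KOH, EtOH) gives the (E)-chalcone F4. Juliá–Colonna epoxidation (poly-L-leucine, urea–H2O2, DBU, THF), which attacks the enone and not the prenyl group, should give the (2R,3S)-epoxy ketone F5. Deallylation with Pd(PPh3)4 and PhSiH3 frees only the phenol that becomes O1, giving hydroxy epoxy ketone F6. With PPTS in CH2Cl2, F6 should close ring C by attack of that phenol on the benzylic epoxide carbon with inversion, giving 21; the oxygen that becomes O5 stays protected, so closure through it is excluded.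

Step 9. The dichloroacetate enolate may decompose or self-condense before it meets the aldehyde, the chloride shift of 15 may be incomplete, and the benzylic chloride next to the ortho-alkoxy ring may ionize during isolation.

The fallback builds the keto ester by epoxide opening and oxidation; it sets out from 11 (with 9) and comes back at 17, which is then isolated and given the catalyst stage of step 10. Darzens condensation of 11 with commercial allyl chloroacetate (KN(SiMe3)2, THF) gives allyl 3-[2-(methoxymethoxy)phenyl]oxirane-2-carboxylate F7. Opening of F7 at the benzylic carbon by the phenoxide of 9 (Cs2CO3, DMF, 70 °C) gives the hydroxy ester allyl 3-[2-formyl-4-methoxy-3,5-bis(methoxymethoxy)-6-(3-methylbut-2-en-1-yl)phenoxy]-2-hydroxy-3-[2-(methoxymethoxy)phenyl]propanoate F8. Dess–Martin oxidation of F8 under base-free conditions gives 17.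

Step 11. Kinetic protonation of enediol 20 anti to the C2 aryl group may give the 2,3-cis isomer, and equilibration to trans may be incomplete. Forcing it with base risks opening ring C through the C3 enolate, which would erase C2; capture of the allyl-palladium fragment at C3 is a further side path.

The fallback sets C3 by stereospecific inversion instead of equilibration; it sets out from 18 and comes back at 21. Decarboxylation under kinetic conditions (Pd(PPh3)4, PhSiH3, CH2Cl2, 0 °C) is taken to the cis isomer (2R,3S)-3-hydroxy-6-methoxy-5,7-bis(methoxymethoxy)-2-[2-(methoxymethoxy)phenyl]-8-(3-methylbut-2-en-1-yl)chroman-4-one F9. Mitsunobu reaction of F9 (4-nitrobenzoic acid, DIAD, PPh3) inverts C3 to the trans 4-nitrobenzoate F10. Mild methanolysis of F10 (catalytic K2CO3, MeOH, 0 °C) gives 21.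

**Further compounds**
F1 | step 10 | 2-(allyloxy)-5-methoxy-4,6-bis(methoxymethoxy)-3-(3-methylbut-2-en-1-yl)benzaldehyde | COCOc1c(C=O)c(OCC=C)c(CC=C(C)C)c(OCOC)c1OC
F2 | step 10 | 1-[2-(allyloxy)-5-methoxy-4,6-bis(methoxymethoxy)-3-(3-methylbut-2-en-1-yl)phenyl]ethan-1-ol (racemic) | COCOc1c(C(C)O)c(OCC=C)c(CC=C(C)C)c(OCOC)c1OC
F3 | step 10 | 1-[2-(allyloxy)-5-methoxy-4,6-bis(methoxymethoxy)-3-(3-methylbut-2-en-1-yl)phenyl]ethan-1-one | COCOc1c(C(C)=O)c(OCC=C)c(CC=C(C)C)c(OCOC)c1OC
F4 | step 10 | (E)-1-[2-(allyloxy)-5-methoxy-4,6-bis(methoxymethoxy)-3-(3-methylbut-2-en-1-yl)phenyl]-3-[2-(methoxymethoxy)phenyl]prop-2-en-1-one | COCOc1c(C(=O)/C=C/c2ccccc2OCOC)c(OCC=C)c(CC=C(C)C)c(OCOC)c1OC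
F5 | step 10 | [2-(allyloxy)-5-methoxy-4,6-bis(methoxymethoxy)-3-(3-methylbut-2-en-1-yl)phenyl][(2R,3S)-3-[2-(methoxymethoxy)phenyl]oxiran-2-yl]methanone | COCOc1c(C(=O)[C@@H]2O[C@H]2c2ccccc2OCOC)c(OCC=C)c(CC=C(C)C)c(OCOC)c1OC
F6 | step 10 | [2-hydroxy-5-methoxy-4,6-bis(methoxymethoxy)-3-(3-methylbut-2-en-1-yl)phenyl][(2R,3S)-3-[2-(methoxymethoxy)phenyl]oxiran-2-yl]methanone | COCOc1c(C(=O)[C@@H]2O[C@H]2c2ccccc2OCOC)c(O)c(CC=C(C)C)c(OCOC)c1OC
F7 | step 9 | allyl 3-[2-(methoxymethoxy)phenyl]oxirane-2-carboxylate (racemic) | C=CCOC(=O)C1OC1c1ccccc1OCOC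
F8 | step 9 | allyl 3-[2-formyl-4-methoxy-3,5-bis(methoxymethoxy)-6-(3-methylbut-2-en-1-yl)phenoxy]-2-hydroxy-3-[2-(methoxymethoxy)phenyl]propanoate (racemic) | C=CCOC(=O)C(O)C(Oc1c(C=O)c(OCOC)c(OC)c(OCOC)c1CC=C(C)C)c1ccccc1OCOC
F9 | step 11 | (2R,3S)-3-hydroxy-6-methoxy-5,7-bis(methoxymethoxy)-2-[2-(methoxymethoxy)phenyl]-8-(3-methylbut-2-en-1-yl)chroman-4-one (2,3-cis) | COc1c(OCOC)c(CC=C(C)C)c2c(c1OCOC)C(=O)[C@@H](O)[C@@H](c1ccccc1OCOC)O2
F10 | step 11 | (2R,3R)-6-methoxy-5,7-bis(methoxymethoxy)-2-[2-(methoxymethoxy)phenyl]-8-(3-methylbut-2-en-1-yl)-4-oxochroman-3-yl 4-nitrobenzoate | COc1c(OCOC)c(CC=C(C)C)c2c(c1OCOC)C(=O)[C@H](OC(=O)c1ccc(cc1)[N+](=O)[O-])[C@@H](c1ccccc1OCOC)O2
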